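The readings come from a simulation on assumed constants; noise was put on by code.

Multiplying equivalents by substrate is the easy step: the flask asked about holds a reagent charge of 0.0810 M, ash holds 0.126 M and cedar 0.126 M.

| flask | substrate | reagent in the second phase | remark | time | volume of the second phase over the first |
|---|---|---|---|---|---|
| alder | 0.060 M | 0.90 equiv | run made earlier |  |  |
| ash | 0.14 M | 0.90 equiv | run made earlier |  |  |
| cedar | 0.090 M | 1.4 equiv | run made earlier |  |  |
| flask | 0.090 M | 0.900 equiv |  | 30 h | 2.0 |

- alder (time / h: target / %, substrate / %): 1.50: 0.7, 101.4; 5.00: 0, 99.9; 8.00: 1.3, 98.1; 12.0: 2.2, 97.1; 20.0: 3.3, 96.8; 25.0: 6.3, 95.0; 30.0: 4.5, 93.2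
- ash (time / h: target / %, substrate / %): 4.00: 1.1, 98.5; 8.00: 3.9, 98.2; 12.0: 5.1, 96.1; 15.0: 5.5, 92.3; 20.0: 7.0, 90.5; 25.0: 8.1, 88.8; 30.0: 10.2, 85.0
- cedar (time / h: target / %, substrate / %): 2.50: 0, 99.9; 5.00: 2.1, 98.4; 8.00: 5.9, 97.7; 15.0: 6.2, 92.6; 30.0: 9.3, 86.6

(each reading ± 1 percentage point)

- in the second phase: reagent in the second phase; everything else is in the first
- charges count per volume of the first phase; a concentration in a rate is the amount of a species over the volume of its own phase; every rate counts per litre of the first phase
- the earlier runs hold the two phases in the same ratio of volumes as the flask asked about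

- alpha: doubling the amount of reagent in the second phase, all else as stated
- delta: doubling the transfer coefficient of the reagent in the second phase, all else as stated

* the target standing at 30 h, as a percentage of the substrate charged
* the change that raises the amount of target at 30 h, in percent of the substrate charged most ("none" if none brings more than 2 percentage points) (alpha / delta / none)
* amount of target at 30 h, in percent of the substrate charged, after alpha

Ash and cedar hold equal charges on different substrate, yet their target readings at 30.0 h differ by 0.9 percentage points, less than the scatter of one reading. So I read percent target as following the reagent charge, as in a reaction pseudo-first-order in substrate. I therefore divide the target at that time by charge and time: alder gives 0.0278 /M/h, ash 0.0270 /M/h, cedar 0.0246 /M/h.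

My first way uses alder and ash, which share the equivalents of the flask: their mean, 0.0274 /M/h, gives 6.65%. My second way uses cedar, which shares its substrate, and gives 5.98%. They part by 0.67 points, less than the scatter, so I keep both. Alder itself reads 6.3% at 25.0 h and then 4.5% at 30.0 h.

I commit to the mean of the two ways, 0.0260 /M/h, the yield coefficient: target as a fraction of substrate charged, per hour and per molar of reagent charge. It gives 6.32%, and doubling the charge gives 12.6%, a gain of 6.3 points, more than the mark. I reckon no number for delta and choose alpha.

The forecast says 7%, alpha and 11.8%, with “the rate about proportional to reagent”.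

The flask gives 6.81%, 0.49 points above my figure. Alpha is best at 5.1 points against 0.32 points for delta, and after alpha the target stands at 11.9%.

    reagent in the reaction phase + target → over-reacted product (k = 7.90 × 10⁻⁵ /M/s)
    2 reagent in the reaction phase → homo dimer (k = 1.20 × 10⁻⁴ /M/s)
    substrate + reagent in the reaction phase → target (k = 7.00 × 10⁻⁵ /M/s)
    target ⇌ isomer of the product (K = 0.610, k = 8.50 × 10⁻⁶ /s)
    reagent in the reaction phase ⇌ reagent in the second phase, rate k5*([reagent in the reaction phase] - [reagent in the second phase]/K5) per volume of the first phase (partition coefficient = 2.00, kL = 1.00 × 10⁻⁴ /s)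

The flask has not come to rest at 30 h: its yield coefficient is 0.0280 /M/h, and target is still made 2.31 times as fast as it is used up, each step taken net. The neighbouring flask, with the same charges read at 3.0 d, stands at 12.0%, a coefficient of 0.0206 /M/h. Left until 300 h, the flask reaches 21.6%, a coefficient of 0.00889 /M/h. Over that stretch substrate falls from 90.6% to 57.0%, reagent in the second phase from 67.8% to 17.8% of its own charge, and isomer of the product climbs from 2.13% to 12.9%.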